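**Retrosynthetic overview**

1. Target 28 ⇐ epoxy acrylic acid 27: the lactone C8–O bond and the free C9–OH arise together when the carboxyl group opens a trans-8,9-epoxide at C8 (5-exo, inversion). The 4,5-epoxide comes from C4–OH/C5–OMs (inversion at C5).
2. Ten-membered ring ⇐ cyclohexane: anionic oxy-Cope rearrangement of the 8-propenyl-3-vinylcyclohexan-8-ol 15 forms C1–C10 and breaks a temporary C3–C8 bond; the enolate is hydroxylated at C9 in the same flask.
3. Enabling feature: C3 and C8 lie 1,6 across the ten-membered ring, so a C3–C8 bond turns C3–C8 into a cyclohexane. Its C8 carries the future lactone oxygen (the alkoxide), and vinyl on C3 (C1=C2) plus propenyl on C8 (C9=C10) make the 3-oxido-1,5-diene. The C4, C5, C6 and C8 oxygens are those of a gallate-type arene.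
4. Cyclohexane ⇐ arene: dearomatisation of 3,4,5-tris(benzyloxy)phenol, addition of a chiral sulfinylmethyl anion (later turned into the propenyl group), two alkoxide-directed conjugate additions (C3, C7), methylation (C4) and reduction (C5).
5. Ring order: six-membered carbocycle (from the arene) → ten-membered ring (key step) → 8,9-epoxide → 4,5-epoxide → γ-lactone (last).

Key step: step 10

Remark (assumptions): germacranolide numbering is used throughout (ring C1–C10; lactone oxygen on C8, hydroxyl on C9, methyl C14 on C10, methyl C15 on C4, lactone carbons C11–C13). Sulfoxide 5 is defined as the enantiomer that steers the first Grignard addition to the enone arm shown in 9; discrimination between the arms is assumed by analogy with trialkylaluminium additions to sulfinylmethyl quinols.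

**Route**

Step 1
Reactants: 1 3,4,5-tris(benzyloxy)benzaldehyde
Product: 3 3,4,5-tris(benzyloxy)phenol, via aryl formate 2 (not isolated)
Conditions: mCPBA, CH2Cl2, 25 °C; then KOH, MeOH/H2O, 0 °C
Reagents that add atoms: 3-chloroperoxybenzoic acid, O=C(OO)c1cccc(Cl)c1
Why: Baeyer–Villiger oxidation of the electron-rich benzaldehyde with aryl migration (Dakin-type) and saponification of the formate should give the phenol; no stereocentre is involved.

Step 2
Reactants: 3 3,4,5-tris(benzyloxy)phenol
Product: 4 3,4,5-tris(benzyloxy)-4-methoxycyclohexa-2,5-dien-1-one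
Conditions: PhI(OAc)2, MeOH, 0 °C
Reagents that add atoms: methanol, CO
Why: oxidative dearomatisation of a para-alkoxyphenol by trivalent iodine, with methanol captured at the para carbon, is the standard entry to quinone monoketals.

Step 3
Reactants: 4 3,4,5-tris(benzyloxy)-4-methoxycyclohexa-2,5-dien-1-one; 5 methyl p-tolyl sulfoxide (the appropriate enantiomer for 9)
Product: 7 2,6-bis(benzyloxy)-4-hydroxy-4-[(p-tolylsulfinyl)methyl]cyclohexa-2,5-dien-1-one, via ketal carbinol 6 (not isolated)
Conditions: 5, LiN(iPr)2, THF, −78 °C; 4, −78 °C; then oxalic acid, THF/H2O, 0 °C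
Reagents that add atoms: water, O
Why: 1,2-addition of the α-sulfinyl carbanion to the dienone carbonyl and mild hydrolysis of the quinone ketal should give the sulfinylmethyl p-quinol; no carbon stereocentre arises because both enone arms are still identical, and sulfur keeps its configuration.

Step 4
Reactants: 7 2,6-bis(benzyloxy)-4-hydroxy-4-[(p-tolylsulfinyl)methyl]cyclohexa-2,5-dien-1-one
Product: 9 4,6-bis(benzyloxy)-8-hydroxy-4-methyl-8-[(p-tolylsulfinyl)methyl]-3-vinylcyclohex-6-en-5-one (target locants; vinyl cis to 8-OH; 4-methyl trans to vinyl), via magnesium enolate 8 (not isolated)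
Conditions: CH2=CHMgBr (3.5 equiv), THF, −78 → −30 °C; then MeI, DMPU, −30 → 0 °C
Reagents that add atoms: vinylmagnesium bromide, C=C[Mg]Br; iodomethane, CI
Why: alkoxide-directed conjugate addition of a Grignard reagent to a p-quinol should deliver vinyl cis to the C8 oxygen on the arm selected by the chelating sulfinyl group (sets C3, makes C8 stereogenic), and C-methylation of the α-benzyloxy enolate anti to the new vinyl group sets C4.

Step 5
Reactants: 9 4,6-bis(benzyloxy)-8-hydroxy-4-methyl-8-[(p-tolylsulfinyl)methyl]-3-vinylcyclohex-6-en-5-one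
Product: 11 4,6-bis(benzyloxy)-7-(1,3-dioxolan-2-ylmethyl)-8-hydroxy-4-methyl-8-[(p-tolylsulfinyl)methyl]-3-vinylcyclohexan-5-one (side chain cis to 8-OH; 6-benzyloxy trans to the side chain), via magnesium enolate 10 (not isolated)
Conditions: (1,3-dioxolan-2-ylmethyl)magnesium bromide (3 equiv), THF, −40 → 0 °C; then MeOH, 25 °C
Reagents that add atoms: (1,3-dioxolan-2-ylmethyl)magnesium bromide, Br[Mg]CC1OCCO1
Why: a second alkoxide-directed conjugate addition to the only remaining (non-enolisable) enone should place the acetal chain at C7 cis to the C8 oxygen, and protonation with equilibration of the α-benzyloxy ketone leaves the C6 benzyloxy group equatorial, trans to the chain.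

Step 6
Reactants: 11 the cyclohexan-5-one from step 5
Product: 12 the corresponding cyclohexane-5,8-diol (5-OH cis to the 4-benzyloxy group and to 8-OH)
Conditions: NaBH4, MeOH, −20 °C
Reagents that add atoms: none
Why: axial hydride attack on the chair ketone, anti to the axial C4 benzyloxy group (Felkin–Anh), should give the equatorial C5 alcohol.

Step 7
Reactants: 12 the cyclohexane-5,8-diol
Product: 13 its 5-O-triethylsilyl ether (8-OH free)
Conditions: Et3SiCl, imidazole, DMF, 0 → 25 °C
Reagents that add atoms: chlorotriethylsilane, CC[Si](Cl)(CC)CC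
Why: silylation should select the secondary C5 hydroxyl over the tertiary C8 carbinol, so that C5 is neither a nucleophile nor a leaving group in the key step.

Step 8
Reactants: 13 the 5-O-triethylsilyl ether
Product: 14 the α-ethylated sulfoxide with a 1-(p-tolylsulfinyl)propyl group on C8 (both C9 epimers)
Conditions: LiN(iPr)2 (2.3 equiv), THF, −78 °C; then EtI, DMPU, −78 → −20 °C
Reagents that add atoms: iodoethane, CCI
Why: C-alkylation of the dianion of a β-hydroxy sulfoxide at the α-sulfinyl carbon introduces C10 and C14; the new centre at C9 is erased in step 9.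

Step 9
Reactants: 14 the α-ethylated sulfoxide
Product: 15 4,6-bis(benzyloxy)-7-(1,3-dioxolan-2-ylmethyl)-4-methyl-8-[(E)-prop-1-enyl]-5-(triethylsilyloxy)-3-vinylcyclohexan-8-ol
Conditions: CaCO3, toluene, 110 °C
Reagents that add atoms: none
Why: thermal syn-elimination of the aryl sulfoxide, possible only towards C10, should give the (E)-propenyl carbinol and remove the auxiliary; the neutral dialkenyl carbinol does not rearrange at this temperature.

Step 10
Reactants: 15 the 8-[(E)-prop-1-enyl]-3-vinylcyclohexan-8-ol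
Product: 17 (9S,10R)-4,6-bis(benzyloxy)-7-(1,3-dioxolan-2-ylmethyl)-9-hydroxy-4,10-dimethyl-5-(triethylsilyloxy)cyclodec-2-en-8-one (E alkene), via potassium enolate 16 (not isolated)
Conditions: KH, 18-crown-6, THF, 0 → 25 °C; then 2-(phenylsulfonyl)-3-phenyloxaziridine, −78 °C
Reagents that add atoms: 2-(phenylsulfonyl)-3-phenyloxaziridine, O=S(=O)(c1ccccc1)N1OC1c1ccccc1
Why: KH/18-crown-6 gives the C8 potassium alkoxide, whose 3-oxido-1,5-diene C1=C2–C3–C8–C9=C10 undergoes an anionic oxy-Cope [3,3] shift through a chair transition state with vinyl and (E)-propenyl both equatorial on the chair cyclohexane (C8–O axial), breaking C3–C8 and forming C1–C10; the closest known reaction type is the ring expansion of trans-1,2-dialkenylcyclohexanols to (E)-cyclodec-5-enones with oxygenation of the resulting enolate. The ten-membered ring is thus closed by a six-centre sigmatropic event (four-carbon ring expansion of the cyclohexane) and not by an end-to-end cyclisation. C10 becomes R because in this chair the methyl of the E-propenyl group is pseudo-equatorial and C1 adds to one defined face of C9=C10; C9 becomes S because the oxaziridine can reach enolate 16 only from its outer face, the inner face being covered by the ring and the as-formed conformation being held by allylic strain between the enolate oxygen and the C10 substituents. The step needs a single [3,3] channel and no transannular electrophile, which the substrate secures: the C7 substituent is saturated, so no second 1,5-diene exists, and C5 bears a silyl ether and not a leaving group, because C9 of the enolate lies directly behind the C5–O bond.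

Step 11
Reactants: 17 the 9-hydroxycyclodec-2-en-8-one
Product: 18 the (8R,9S,10R)-cyclodec-2-ene-8,9-diol
Conditions: Zn(BH4)2, Et2O, −20 °C
Reagents that add atoms: none
Why: chelation-controlled reduction of the α-hydroxy ketone (zinc bridging the C8 and C9 oxygens, hydride from the outer face) should give the 8,9-anti diol and sets C8 as R.

Step 12
Reactants: 18 the 8,9-diol
Product: 20 the (8R,9R)-8,9-epoxide with free 5-OH, via hydroxy tosylate 19 (not isolated)
Conditions: TsCl, Et3N, Bu2SnO (cat.), CH2Cl2, 0 °C; then Bu4NF, THF, 0 → 25 °C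
Reagents that add atoms: none
Why: tin-mediated monosulfonylation should pick the more accessible, outward-pointing C9 hydroxyl, and fluoride-induced closure by the C8 alkoxide with inversion at C9 (Williamson-type) gives the trans-epoxide while the hydrogen fluoride released frees the C5 hydroxyl.

Step 13
Reactants: 20 the 8,9-epoxide with free 5-OH
Product: 21 its 5-O-methanesulfonate
Conditions: MsCl, Et3N, 4-(dimethylamino)pyridine (cat.), CH2Cl2, 0 °C
Reagents that add atoms: methanesulfonyl chloride, CS(=O)(=O)Cl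
Why: sulfene-type mesylation of the only free hydroxyl installs the C5 leaving group now that no carbanion sits across the ring.

Step 14
Reactants: 21 the 5-O-methanesulfonate
Product: 22 the saturated 4,6-diol (8,9-epoxide, 5-mesylate and dioxolane retained)
Conditions: H2 (1 atm), Pd(OH)2/C, EtOAc/EtOH, 25 °C
Reagents that add atoms: none
Why: heterogeneous hydrogenation should saturate the C2=C3 alkene and cleave both benzyl ethers by hydrogenolysis without touching the epoxide, mesylate or acetal.

Step 15
Reactants: 22 the saturated 4,6-diol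
Product: 23 its 6-O-(3-methylbut-2-enoyl) ester
Conditions: 3-methylbut-2-enoyl chloride, pyridine, 4-(dimethylamino)pyridine (cat.), CH2Cl2, 0 °C
Reagents that add atoms: 3-methylbut-2-enoyl chloride, CC(C)=CC(=O)Cl
Why: acylation should occur only at the secondary C6 hydroxyl, since the C4 hydroxyl is tertiary and C8/C9 are masked as the epoxide.

Step 16
Reactants: 23 the 6-O-(3-methylbut-2-enoyl) ester
Product: 24 the C12 aldehyde (C7–CH2–CHO)
Conditions: pyridinium p-toluenesulfonate, acetone/H2O, 45 °C
Reagents that add atoms: water, O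
Why: mild acid hydrolysis of the dioxolane should give the aldehyde, which cannot form a lactol because the C5, C6 and C8 oxygens are blocked.

Step 17
Reactants: 24 the C12 aldehyde
Product: 26 the α-methylene aldehyde bearing the (4R,5R)-4,5-epoxide and the 8,9-epoxide, via epoxy aldehyde 25 (not isolated)
Conditions: DBU, MeCN, 25 °C; then Me2N=CH2 I, 25 °C
Reagents that add atoms: dimethylmethyleneammonium iodide, C=[N+](C)C.[I-]
Why: the tertiary C4 alkoxide displaces the C5 mesylate with inversion to give the trans-4,5-epoxide, and a Mannich reaction of the aldehyde with the iminium salt followed by amine elimination gives the 2-substituted acrolein.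

Step 18
Reactants: 26 the α-methylene aldehyde
Product: 28 (4R,5R,6R,7S,8S,9R,10R)-4,5-epoxy-9-hydroxy-6-(3-methylbut-2-enoyloxy)germacr-11(13)-en-12,8-olide (target), via acrylic acid 27 (not isolated)
Conditions: NaClO2, NaH2PO4, 2-methylbut-2-ene, t-BuOH/H2O, 0 → 25 °C
Reagents that add atoms: sodium chlorite, [Na+].[O-]Cl=O
Why: Pinnick oxidation gives the acrylic acid, whose carboxyl group should open the 8,9-epoxide at C8 in the 5-exo mode with inversion, forming the trans-fused α-methylene γ-lactone (8S) and releasing the C9 hydroxyl (9R).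

**Compound list**

1 | 3,4,5-tris(benzyloxy)benzaldehyde | O=Cc1cc(OCc2ccccc2)c(OCc2ccccc2)c(OCc2ccccc2)c1 | starting material
2 | 3,4,5-tris(benzyloxy)phenyl formate | O=COc1cc(OCc2ccccc2)c(OCc2ccccc2)c(OCc2ccccc2)c1 | intermediate
3 | 3,4,5-tris(benzyloxy)phenol | Oc1cc(OCc2ccccc2)c(OCc2ccccc2)c(OCc2ccccc2)c1 | intermediate
4 | 3,4,5-tris(benzyloxy)-4-methoxycyclohexa-2,5-dien-1-one | O=C1C=C(OCc2ccccc2)C(OC)(OCc2ccccc2)C(OCc2ccccc2)=C1 | intermediate
5 | methyl p-tolyl sulfoxide (enantiopure; the structures of 5–14 and F2 do not show the hand of the sulfinyl group) | CS(=O)c1ccc(C)cc1 | starting material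
6 | 3,4,5-tris(benzyloxy)-4-methoxy-1-[(p-tolylsulfinyl)methyl]cyclohexa-2,5-dien-1-ol (both cis/trans isomers at the ketal carbon) | OC1(CS(=O)c2ccc(C)cc2)C=C(OCc2ccccc2)C(OC)(OCc2ccccc2)C(OCc2ccccc2)=C1 | intermediate
7 | 2,6-bis(benzyloxy)-4-hydroxy-4-[(p-tolylsulfinyl)methyl]cyclohexa-2,5-dien-1-one | O=C1C(OCc2ccccc2)=CC(O)(CS(=O)c2ccc(C)cc2)C=C1OCc2ccccc2 | intermediate
8 | bis(bromomagnesium) C4=C5 enolate/C8 alkoxide of the vinyl adduct (vinyl at C3 cis to the C8 oxygen) | C=C[C@H]1C(OCc2ccccc2)=C([O-])C(OCc2ccccc2)=C[C@]1([O-])CS(=O)c1ccc(C)cc1.[Mg+2].[Mg+2].[Br-].[Br-] | intermediate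
9 | 4,6-bis(benzyloxy)-8-hydroxy-4-methyl-8-[(p-tolylsulfinyl)methyl]-3-vinylcyclohex-6-en-5-one (ring atoms carry target locants C3–C8; 3-vinyl and 4-benzyloxy cis to 8-OH, 4-methyl trans) | C=C[C@H]1[C@@](C)(OCc2ccccc2)C(=O)C(OCc2ccccc2)=C[C@]1(O)CS(=O)c1ccc(C)cc1 | intermediate
10 | bis(bromomagnesium) C5=C6 enolate/C8 alkoxide of the side-chain adduct (side chain at C7 cis to the C8 oxygen) | C=C[C@H]1[C@@](C)(OCc2ccccc2)C([O-])=C(OCc2ccccc2)[C@@H](CC2OCCO2)[C@]1([O-])CS(=O)c1ccc(C)cc1.[Mg+2].[Mg+2].[Br-].[Br-] | intermediate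
11 | 4,6-bis(benzyloxy)-7-(1,3-dioxolan-2-ylmethyl)-8-hydroxy-4-methyl-8-[(p-tolylsulfinyl)methyl]-3-vinylcyclohexan-5-one (3-vinyl, 4-benzyloxy, 7-side chain and 8-OH on one face; 4-methyl and 6-benzyloxy on the other) | C=C[C@H]1[C@@](C)(OCc2ccccc2)C(=O)[C@H](OCc2ccccc2)[C@@H](CC2OCCO2)[C@]1(O)CS(=O)c1ccc(C)cc1 | intermediate
12 | the corresponding cyclohexane-5,8-diol (5-OH on the face of 4-benzyloxy and 8-OH) | C=C[C@H]1[C@@](C)(OCc2ccccc2)[C@@H](O)[C@H](OCc2ccccc2)[C@@H](CC2OCCO2)[C@]1(O)CS(=O)c1ccc(C)cc1 | intermediate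
13 | 5-O-triethylsilyl ether of 12 | C=C[C@H]1[C@@](C)(OCc2ccccc2)[C@@H](O[Si](CC)(CC)CC)[C@H](OCc2ccccc2)[C@@H](CC2OCCO2)[C@]1(O)CS(=O)c1ccc(C)cc1 | intermediate
14 | analogue of 13 with a 1-(p-tolylsulfinyl)propyl group on C8 (both C9 epimers) | C=C[C@H]1[C@@](C)(OCc2ccccc2)[C@@H](O[Si](CC)(CC)CC)[C@H](OCc2ccccc2)[C@@H](CC2OCCO2)[C@]1(O)C(CC)S(=O)c1ccc(C)cc1 | intermediate
15 | 4,6-bis(benzyloxy)-7-(1,3-dioxolan-2-ylmethyl)-4-methyl-8-[(E)-prop-1-enyl]-5-(triethylsilyloxy)-3-vinylcyclohexan-8-ol (vinyl and propenyl trans; 8-OH cis to vinyl) | C=C[C@H]1[C@@](C)(OCc2ccccc2)[C@@H](O[Si](CC)(CC)CC)[C@H](OCc2ccccc2)[C@@H](CC2OCCO2)[C@]1(O)/C=C/C | intermediate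
16 | potassium C8=C9 enolate of the ring-expanded cyclodeca-2,8-diene (C7 and C10 trans across C8=C9; 10R) | [O-]/C1=C\[C@H](C)C/C=C/[C@@](C)(OCc2ccccc2)[C@@H](O[Si](CC)(CC)CC)[C@H](OCc2ccccc2)[C@H]1CC3OCCO3.[K+] | intermediate
17 | (9S,10R)-4,6-bis(benzyloxy)-7-(1,3-dioxolan-2-ylmethyl)-9-hydroxy-4,10-dimethyl-5-(triethylsilyloxy)cyclodec-2-en-8-one (2E; C4–C7 as in 15) | O=C1[C@@H](O)[C@H](C)C/C=C/[C@@](C)(OCc2ccccc2)[C@@H](O[Si](CC)(CC)CC)[C@H](OCc2ccccc2)[C@H]1CC3OCCO3 | intermediate
18 | the corresponding (8R,9S,10R)-cyclodec-2-ene-8,9-diol | O[C@H]1[C@@H](O)[C@H](C)C/C=C/[C@@](C)(OCc2ccccc2)[C@@H](O[Si](CC)(CC)CC)[C@H](OCc2ccccc2)[C@H]1CC3OCCO3 | intermediate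
19 | 9-O-(p-toluenesulfonate) of diol 18 | O[C@H]1[C@@H](OS(=O)(=O)c2ccc(C)cc2)[C@H](C)C/C=C/[C@@](C)(OCc2ccccc2)[C@@H](O[Si](CC)(CC)CC)[C@H](OCc2ccccc2)[C@H]1CC3OCCO3 | intermediate
20 | (8R,9R,10R)-8,9-epoxy-4,6-bis(benzyloxy)-7-(1,3-dioxolan-2-ylmethyl)-4,10-dimethylcyclodec-2-en-5-ol (trans-epoxide) | O1[C@H]2[C@H]1[C@H](C)C/C=C/[C@@](C)(OCc3ccccc3)[C@@H](O)[C@H](OCc3ccccc3)[C@H]2CC4OCCO4 | intermediate
21 | 5-O-methanesulfonate of 20 | O1[C@H]2[C@H]1[C@H](C)C/C=C/[C@@](C)(OCc3ccccc3)[C@@H](OS(C)(=O)=O)[C@H](OCc3ccccc3)[C@H]2CC4OCCO4 | intermediate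
22 | 8,9-epoxy-7-(1,3-dioxolan-2-ylmethyl)-4,6-dihydroxy-4,10-dimethylcyclodecan-5-yl methanesulfonate | O1[C@H]2[C@H]1[C@H](C)CCC[C@@](C)(O)[C@@H](OS(C)(=O)=O)[C@H](O)[C@H]2CC4OCCO4 | intermediate
23 | 6-O-(3-methylbut-2-enoyl) ester of 22 | O1[C@H]2[C@H]1[C@H](C)CCC[C@@](C)(O)[C@@H](OS(C)(=O)=O)[C@H](OC(=O)C=C(C)C)[C@H]2CC4OCCO4 | intermediate
24 | aldehyde from 23 (C7–CH2–CHO) | O1[C@H]2[C@H]1[C@H](C)CCC[C@@](C)(O)[C@@H](OS(C)(=O)=O)[C@H](OC(=O)C=C(C)C)[C@H]2CC=O | intermediate
25 | (4R,5R)-4,5:8,9-diepoxy aldehyde (C7–CH2–CHO; 6-O-senecioyl) | O1[C@H]2[C@H]1[C@H](C)CCC[C@@]3(C)O[C@@H]3[C@H](OC(=O)C=C(C)C)[C@H]2CC=O | intermediate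
26 | 4,5:8,9-diepoxy α-methylene aldehyde (C7–C(=CH2)–CHO) | O1[C@H]2[C@H]1[C@H](C)CCC[C@@]3(C)O[C@@H]3[C@H](OC(=O)C=C(C)C)[C@H]2C(=C)C=O | intermediate
27 | 4,5:8,9-diepoxy acrylic acid (C7–C(=CH2)–CO2H) | O1[C@H]2[C@H]1[C@H](C)CCC[C@@]3(C)O[C@@H]3[C@H](OC(=O)C=C(C)C)[C@H]2C(=C)C(=O)O | intermediate
28 | (4R,5R,6R,7S,8S,9R,10R)-4,5-epoxy-9-hydroxy-6-(3-methylbut-2-enoyloxy)germacr-11(13)-en-12,8-olide | C=C1C(=O)O[C@@H]2[C@H](O)[C@H](C)CCC[C@@]3(C)O[C@@H]3[C@H](OC(=O)C=C(C)C)[C@@H]12 | target

**Summary**

Total steps: 18. Longest linear sequence: 18 steps (1 → 28); 5 and all reagents are purchased.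

The three steps most likely to fail:

Step 10. Enolate 16 may be consumed by proton transfer towards C7 (with β-elimination of the C6 benzyloxy group) or by addition to the sulfonimine released from the oxaziridine, and oxygen transfer to the hindered potassium enolate may be slow. The fallback sets out from 15: the rearrangement is run as before, but the enolate is quenched at −78 °C with Me3SiCl/Et3N to give the isolable trimethylsilyl enol ether F1. Epoxidation of F1 from its outer face with dimethyldioxirane (acetone/CH2Cl2, −78 °C) and silyl cleavage on work-up with dilute citric acid (Rubottom oxidation) should return the route at 17.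

Step 4. The remote sulfinyl group may discriminate poorly between the two enone arms, 1,2-addition to the dienone carbonyl may compete, and alkylation of the magnesium enolate may be slow or occur on oxygen. The fallback sets out from 7: the directed vinyl addition is run alone and the enolate and alkoxide are silylated (Me3SiCl, Et3N) to give the bis(trimethylsilyl) derivative F2, which can be freed from its arm isomer by chromatography because the two are diastereomers. Fluoride-promoted regiospecific methylation of the silyl enol ether (benzyltrimethylammonium fluoride, MeI, THF, 0 °C), which also cleaves the tertiary silyl ether, should return the route at 9.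

Step 12. Sulfonylation may occur at the C8 hydroxyl or at both hydroxyls, and closure would then give the diastereomeric epoxide. The fallback sets out from 17, in which the C9 hydroxyl is the only free one: tosylation (TsCl, 4-(dimethylamino)pyridine, pyridine, 0 °C) gives the α-tosyloxy ketone F3, so the site of activation is fixed before the diol exists. Reduction of the ketone with NaBH4 in MeOH at −40 °C, with hydride again expected from the outer face of the ring (this fallback trades the regiochemical risk for that facial-selectivity risk), should return the route at 19, which is closed with Bu4NF as in step 12.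

Further compounds
F1 | step 10 | trimethylsilyl enol ether of the ring-expanded ketone (C8–OSiMe3, C8=C9; otherwise as 16) | C[Si](C)(C)O/C1=C\[C@H](C)C/C=C/[C@@](C)(OCc2ccccc2)[C@@H](O[Si](CC)(CC)CC)[C@H](OCc2ccccc2)[C@H]1CC3OCCO3
F2 | step 4 | bis(trimethylsilyl) derivative of the vinyl adduct (C5 silyl enol ether and C8 silyl ether; otherwise as 8) | C=C[C@H]1C(OCc2ccccc2)=C(O[Si](C)(C)C)C(OCc2ccccc2)=C[C@]1(O[Si](C)(C)C)CS(=O)c1ccc(C)cc1
F3 | step 12 | 9-O-(p-toluenesulfonate) of α-hydroxy ketone 17 | O=C1[C@@H](OS(=O)(=O)c2ccc(C)cc2)[C@H](C)C/C=C/[C@@](C)(OCc2ccccc2)[C@@H](O[Si](CC)(CC)CC)[C@H](OCc2ccccc2)[C@H]1CC3OCCO3
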